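**Plan**

- Retrosynthesis, first cut: the benzylic C-4–O aryl ether between the two lactone units. This reveals one common monomer, a cis-(3R,4R)-4-hydroxy-3-methylisochroman-1-one, used twice: as the C-4 alcohol for unit A (aryl-ether lactone) and as the 6-phenol for unit B (4-hydroxy lactone).
- Second cut, in the monomer: the lactone O–C-3 bond together with the C-4–O bond, back to a flat, achiral methyl ortho-(E)-propenylbenzoate.
- Enabling feature: the (E)-CH=CH–CH3 chain sits on the arene carbon next to the ester-bearing carbon, so the ester carbonyl oxygen can reach the methyl-bearing alkene carbon and close the six-membered lactone when the alkene is oxidatively activated (umpolung) by a chiral aryl-λ3-iodane.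
- Forward: methyl 4-O-methylgallate → bis-silyl ether → benzylic alcohol → ortho-bromide → aldehyde → (E)-propenyl arene → benzoate; oxylactonisation; O-silylation and aryl desilylation give the phenol partner; Mitsunobu coupling; global desilylation.
- Stereochemistry: the E geometry plus net syn dioxygenation gives cis; the (S,S)-lactate reagent chooses the face (3R,4R) for both units; C-4 of unit A (S) comes from Mitsunobu inversion. All four stereocentres derive from the one reagent-controlled step.

Key step: step 9

Assumption: the (S,S)-lactate reagent is taken to deliver the 3R,4R lactone from the (E)-alkene, by analogy with the oxylactonisation of ortho-(E)-alkenylbenzoates by such reagents; if the sense proves opposite, the enantiomeric reagent made from methyl (S)-lactate is used with no other change.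

**Route**

Step 1
Reactants: 1 methyl 3,5-dihydroxy-4-methoxybenzoate
Product: 2 methyl 4-methoxy-3,5-bis(triisopropylsilyloxy)benzoate
Conditions: i-Pr3SiCl (2.4 equiv), imidazole, DMF, rt
Reagents that add atoms: triisopropylsilyl chloride, CC(C)[Si](Cl)(C(C)C)C(C)C
Why: Imidazole-promoted silylation of both phenols should be clean, and the triisopropylsilyl ethers should survive hydride, low-temperature organolithium and the acidic key step yet leave with fluoride at the end (silyl ether protection).

Step 2
Reactants: 2 methyl 4-methoxy-3,5-bis(triisopropylsilyloxy)benzoate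
Product: 3 [4-methoxy-3,5-bis(triisopropylsilyloxy)phenyl]methanol
Conditions: i-Bu2AlH, CH2Cl2, −78 → 0 °C; aqueous potassium sodium tartrate (KNaC4H4O6)
Reagents that add atoms: none
Why: Hydride reduction of the methyl ester to the benzylic alcohol should leave the aryl silyl ethers untouched (ester reduction).

Step 3
Reactants: 3 [4-methoxy-3,5-bis(triisopropylsilyloxy)phenyl]methanol
Product: 4 [2-bromo-4-methoxy-3,5-bis(triisopropylsilyloxy)phenyl]methanol
Conditions: NBS, MeCN, −20 → 0 °C
Reagents that add atoms: N-bromosuccinimide, O=C1CCC(=O)N1Br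
Why: The two free ring positions are equivalent by symmetry and each is ortho to one silyloxy group and para to the other, so electrophilic aromatic bromination should give a single monobromide.

Step 4
Reactants: 4 [2-bromo-4-methoxy-3,5-bis(triisopropylsilyloxy)phenyl]methanol
Product: 5 2-bromo-4-methoxy-3,5-bis(triisopropylsilyloxy)benzaldehyde
Conditions: MnO2, CH2Cl2, rt
Reagents that add atoms: none
Why: MnO2 oxidises benzylic alcohols selectively to aldehydes without over-oxidation (benzylic oxidation).

Step 5
Reactants: 5 2-bromo-4-methoxy-3,5-bis(triisopropylsilyloxy)benzaldehyde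
Product: 6 2-bromo-4-methoxy-1-[(E)-prop-1-enyl]-3,5-bis(triisopropylsilyloxy)benzene
Conditions: CH3CHI2, CrCl2, THF, rt
Reagents that add atoms: 1,1-diiodoethane, CC(I)I
Why: The Takai–Utimoto alkylidenation with the geminal dichromium reagent should give the (E)-alkene predominantly, fixing the geometry that later dictates the cis relationship, while divalent chromium leaves the aryl bromide alone.

Step 6
Reactants: 6 2-bromo-4-methoxy-1-[(E)-prop-1-enyl]-3,5-bis(triisopropylsilyloxy)benzene
Product: 8 methyl 3-methoxy-6-[(E)-prop-1-enyl]-2,4-bis(triisopropylsilyloxy)benzoate, via aryllithium 7 (not isolated)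
Conditions: n-BuLi, THF, −78 °C; then ClCO2Me, −78 → 0 °C
Reagents that add atoms: methyl chloroformate, COC(=O)Cl
Why: Bromine–lithium exchange at −78 °C should outrun silyl migration and addition to the styrene, and the aryllithium is acylated by the small chloroformate (halogen–metal exchange, acylation).

Step 7
Reactants: 9 2-iodoresorcinol (2-iodobenzene-1,3-diol); 10 methyl (R)-lactate (two equivalents in all, one for each phenol)
Product: 11 dimethyl (2S,2'S)-2,2'-[(2-iodo-1,3-phenylene)bis(oxy)]dipropanoate
Conditions: 10 (2.2 equiv), PPh3 (2.2 equiv), DIAD (2.2 equiv), THF, 0 °C → rt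
Reagents that add atoms: methyl (R)-lactate (the second equivalent of 10), C[C@@H](O)C(=O)OC
Why: Double Mitsunobu etherification joins one lactate unit to each of the two phenols of 9 with loss of two molecules of water, and each substitution should proceed with inversion at the lactate centre, turning R into S.

Step 8
Reactants: 11 dimethyl (2S,2'S)-2,2'-[(2-iodo-1,3-phenylene)bis(oxy)]dipropanoate
Product: 12 dimethyl (2S,2'S)-2,2'-[(2-[bis(trifluoroacetoxy)-λ3-iodanyl]-1,3-phenylene)bis(oxy)]dipropanoate
Conditions: KHSO5 (as 2KHSO5·KHSO4·K2SO4), CF3CO2H, CHCl3, rt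
Reagents that add atoms: trifluoroacetic acid, OC(=O)C(F)(F)F
Why: Peroxymonosulfate in trifluoroacetic acid is a standard way to oxidise an aryl iodide to its trivalent iodine bis(trifluoroacetate), and the lactate esters should tolerate it.

Step 9
Reactants: 8 methyl 3-methoxy-6-[(E)-prop-1-enyl]-2,4-bis(triisopropylsilyloxy)benzoate; 12 the chiral aryl-λ3-iodane bis(trifluoroacetate)
Product: 14 (3R,4R)-4-hydroxy-7-methoxy-3-methyl-6,8-bis(triisopropylsilyloxy)isochroman-1-one, via 4-O-trifluoroacetate 13 (not isolated)
Conditions: 12 (1.3 equiv), CH2Cl2, −78 → −20 °C; then MeOH/aqueous NaH2PO4–Na2HPO4 buffer (pH 7), 0 °C → rt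
Reagents that add atoms: iodane 12, COC(=O)[C@H](C)Oc1cccc(O[C@@H](C)C(=O)OC)c1I(OC(=O)C(F)(F)F)OC(=O)C(F)(F)F (one trifluoroacetate oxygen becomes the C-4 oxygen)
Why: The electrophilic aryl-λ3-iodane binds one face of the (E)-alkene, trifluoroacetate opens the iodonium at the benzylic carbon anti to iodine, and the ester carbonyl oxygen then displaces the aryl-λ3-iodanyl nucleofuge at the methyl-bearing carbon with inversion, so that the lactone O–C-3 bond forms and the cyclic dioxacarbenium ion loses its O-methyl group to trifluoroacetate. The closest known reaction type is the endo-selective oxylactonisation of ortho-alk-1-enylbenzoates by lactate-derived chiral aryl-λ3-iodanes, an oxidative umpolung of the alkene that joins two oxygen nucleophiles to its two carbons. The six-membered ring closes in a 6-endo sense with respect to the alkene (formally a 6-exo-tet displacement at C-3). C-3 and C-4 arise together: their absolute configuration is controlled by the two (S)-lactate arms of the reagent, which select the alkene face, and their cis relationship by the E geometry combined with one anti addition and one invertive substitution, a net syn dioxygenation. The step needs face selectivity, six- over five-membered closure and stereospecific substitution at C-4; the ester, twisted out of the arene plane by the flanking silyloxy group, should compete poorly for the benzylic carbon but is well placed for C-3, and the methoxy group para to the benzylic carbon is turned out of conjugation by its two silyloxy neighbours, which should curb ionisation. Buffered aqueous-methanolic solvolysis then frees the C-4 hydroxyl from the labile trifluoroacetate without base.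

Step 10
Reactants: 14 (3R,4R)-4-hydroxy-7-methoxy-3-methyl-6,8-bis(triisopropylsilyloxy)isochroman-1-one
Product: 15 (3R,4R)-4-(tert-butyldimethylsilyloxy)-7-methoxy-3-methyl-6,8-bis(triisopropylsilyloxy)isochroman-1-one
Conditions: t-BuMe2SiOTf, 2,6-lutidine, CH2Cl2, −78 → 0 °C
Reagents that add atoms: tert-butyldimethylsilyl triflate, CC(C)(C)[Si](C)(C)OS(=O)(=O)C(F)(F)F
Why: Silyl triflate with a hindered pyridine base silylates the secondary alcohol without forming an alkoxide, so migration of the lactone to the five-membered isomer should be avoided (silyl ether protection).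

Step 11
Reactants: 15 (3R,4R)-4-(tert-butyldimethylsilyloxy)-7-methoxy-3-methyl-6,8-bis(triisopropylsilyloxy)isochroman-1-one
Product: 16 (3R,4R)-4-(tert-butyldimethylsilyloxy)-6,8-dihydroxy-7-methoxy-3-methylisochroman-1-one
Conditions: KHF2, MeOH, rt
Reagents that add atoms: none
Why: Bifluoride in methanol should cleave the aryl silyl ethers, whose phenoxides are good leaving groups, while the hindered secondary alkyl silyl ether stays (chemoselective desilylation).

Step 12
Reactants: 14 (3R,4R)-4-hydroxy-7-methoxy-3-methyl-6,8-bis(triisopropylsilyloxy)isochroman-1-one; 16 (3R,4R)-4-(tert-butyldimethylsilyloxy)-6,8-dihydroxy-7-methoxy-3-methylisochroman-1-one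
Product: 17 (3R,4S)-4-{[(3R,4R)-4-(tert-butyldimethylsilyloxy)-8-hydroxy-7-methoxy-3-methyl-1-oxoisochroman-6-yl]oxy}-7-methoxy-3-methyl-6,8-bis(triisopropylsilyloxy)isochroman-1-one
Conditions: PPh3, DIAD, toluene, 0 °C → rt
Reagents that add atoms: none
Why: In this Mitsunobu etherification the more acidic, unchelated 6-hydroxyl of 16 (para to the lactone carbonyl) should react in preference to the hydrogen-bonded 8-hydroxyl, displacing the alkoxyphosphonium of 14 from the face anti to the C-3 methyl with inversion, which sets C-4 of unit A as S.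

Step 13
Reactants: 17 the tris-silylated dimer
Product: 18 (3R,4S)-4-{[(3R,4R)-4,8-dihydroxy-7-methoxy-3-methyl-1-oxoisochroman-6-yl]oxy}-6,8-dihydroxy-7-methoxy-3-methylisochroman-1-one (CNP0139537.4)
Conditions: Bu4NF, AcOH (1:1), THF, 0 °C → rt
Reagents that add atoms: none
Why: Acetic-acid-buffered fluoride should remove the two aryl silyl ethers and the alkyl silyl ether in one operation, while the buffering suppresses base-induced lactone migration and leaves the benzylic aryl ether intact (global desilylation).

**Compound list**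

1 | methyl 3,5-dihydroxy-4-methoxybenzoate | COC(=O)c1cc(O)c(OC)c(O)c1 | starting material
2 | methyl 4-methoxy-3,5-bis(triisopropylsilyloxy)benzoate | COC(=O)c1cc(O[Si](C(C)C)(C(C)C)C(C)C)c(OC)c(O[Si](C(C)C)(C(C)C)C(C)C)c1 | intermediate
3 | [4-methoxy-3,5-bis(triisopropylsilyloxy)phenyl]methanol | OCc1cc(O[Si](C(C)C)(C(C)C)C(C)C)c(OC)c(O[Si](C(C)C)(C(C)C)C(C)C)c1 | intermediate
4 | [2-bromo-4-methoxy-3,5-bis(triisopropylsilyloxy)phenyl]methanol | OCc1cc(O[Si](C(C)C)(C(C)C)C(C)C)c(OC)c(O[Si](C(C)C)(C(C)C)C(C)C)c1Br | intermediate
5 | 2-bromo-4-methoxy-3,5-bis(triisopropylsilyloxy)benzaldehyde | O=Cc1cc(O[Si](C(C)C)(C(C)C)C(C)C)c(OC)c(O[Si](C(C)C)(C(C)C)C(C)C)c1Br | intermediate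
6 | 2-bromo-4-methoxy-1-[(E)-prop-1-enyl]-3,5-bis(triisopropylsilyloxy)benzene | C/C=C/c1cc(O[Si](C(C)C)(C(C)C)C(C)C)c(OC)c(O[Si](C(C)C)(C(C)C)C(C)C)c1Br | intermediate
7 | {3-methoxy-6-[(E)-prop-1-enyl]-2,4-bis(triisopropylsilyloxy)phenyl}lithium (not isolated) | [Li]c1c(/C=C/C)cc(O[Si](C(C)C)(C(C)C)C(C)C)c(OC)c1O[Si](C(C)C)(C(C)C)C(C)C | intermediate
8 | methyl 3-methoxy-6-[(E)-prop-1-enyl]-2,4-bis(triisopropylsilyloxy)benzoate | COC(=O)c1c(/C=C/C)cc(O[Si](C(C)C)(C(C)C)C(C)C)c(OC)c1O[Si](C(C)C)(C(C)C)C(C)C | intermediate
9 | 2-iodoresorcinol (2-iodobenzene-1,3-diol) | Oc1cccc(O)c1I | starting material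
10 | methyl (R)-lactate | C[C@@H](O)C(=O)OC | starting material
11 | dimethyl (2S,2'S)-2,2'-[(2-iodo-1,3-phenylene)bis(oxy)]dipropanoate | COC(=O)[C@H](C)Oc1cccc(O[C@@H](C)C(=O)OC)c1I | intermediate
12 | dimethyl (2S,2'S)-2,2'-[(2-[bis(trifluoroacetoxy)-λ3-iodanyl]-1,3-phenylene)bis(oxy)]dipropanoate | COC(=O)[C@H](C)Oc1cccc(O[C@@H](C)C(=O)OC)c1I(OC(=O)C(F)(F)F)OC(=O)C(F)(F)F | intermediate
13 | (3R,4R)-7-methoxy-3-methyl-1-oxo-6,8-bis(triisopropylsilyloxy)isochroman-4-yl trifluoroacetate (not isolated) | COc1c(O[Si](C(C)C)(C(C)C)C(C)C)cc2c(c1O[Si](C(C)C)(C(C)C)C(C)C)C(=O)O[C@H](C)[C@@H]2OC(=O)C(F)(F)F | intermediate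
14 | (3R,4R)-4-hydroxy-7-methoxy-3-methyl-6,8-bis(triisopropylsilyloxy)isochroman-1-one (3-methyl and 4-hydroxyl cis) | COc1c(O[Si](C(C)C)(C(C)C)C(C)C)cc2c(c1O[Si](C(C)C)(C(C)C)C(C)C)C(=O)O[C@H](C)[C@@H]2O | intermediate
15 | (3R,4R)-4-(tert-butyldimethylsilyloxy)-7-methoxy-3-methyl-6,8-bis(triisopropylsilyloxy)isochroman-1-one | COc1c(O[Si](C(C)C)(C(C)C)C(C)C)cc2c(c1O[Si](C(C)C)(C(C)C)C(C)C)C(=O)O[C@H](C)[C@@H]2O[Si](C)(C)C(C)(C)C | intermediate
16 | (3R,4R)-4-(tert-butyldimethylsilyloxy)-6,8-dihydroxy-7-methoxy-3-methylisochroman-1-one | COc1c(O)cc2c(c1O)C(=O)O[C@H](C)[C@@H]2O[Si](C)(C)C(C)(C)C | intermediate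
17 | (3R,4S)-4-{[(3R,4R)-4-(tert-butyldimethylsilyloxy)-8-hydroxy-7-methoxy-3-methyl-1-oxoisochroman-6-yl]oxy}-7-methoxy-3-methyl-6,8-bis(triisopropylsilyloxy)isochroman-1-one | COc1c(O[Si](C(C)C)(C(C)C)C(C)C)cc2c(c1O[Si](C(C)C)(C(C)C)C(C)C)C(=O)O[C@H](C)[C@H]2Oc1cc2c(c(O)c1OC)C(=O)O[C@H](C)[C@@H]2O[Si](C)(C)C(C)(C)C | intermediate
18 | (3R,4S)-4-{[(3R,4R)-4,8-dihydroxy-7-methoxy-3-methyl-1-oxoisochroman-6-yl]oxy}-6,8-dihydroxy-7-methoxy-3-methylisochroman-1-one | COc1c(O)cc2c(c1O)C(=O)O[C@H](C)[C@H]2Oc1cc2c(c(O)c1OC)C(=O)O[C@H](C)[C@@H]2O | target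

**Step count and risks**

Total steps: 13. Longest linear sequence: 11 (steps 1–6 and 9–13); steps 7 and 8 are the reagent branch.

Steps most likely to fail:

1. Step 9. Possible failures are poor facial selectivity, closure of the five-membered lactone by attack of the ester at the benzylic carbon, ionisation at the benzylic carbon with loss of the cis relationship, or oxidation of the electron-rich arene by trivalent iodine. The fallback sets out from 14 of insufficient stereochemical purity (any mixture of its stereoisomers, including material made with achiral PhI(OCOCF3)2). Dess–Martin oxidation should give 7-methoxy-3-methyl-6,8-bis(triisopropylsilyloxy)isochroman-1,4-dione F1, whose C-3 centre epimerises through the enol. Asymmetric transfer hydrogenation under dynamic kinetic resolution (RuCl(p-cymene)[(S,S)-TsDPEN], HCO2H/Et3N) should then deliver hydride anti to the methyl group and return cis-(3R,4R)-14, where the route resumes.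

2. Step 12. Possible failures are elimination of the activated alcohol to the isocoumarin, partial ionisation with incomplete inversion, slow reaction of the hindered alcohol, or etherification at the chelated 8-hydroxyl. The fallback sets out from 14, which with Cl3CCN and catalytic DBU (CH2Cl2, 0 °C) should give (3R,4R)-7-methoxy-3-methyl-1-oxo-6,8-bis(triisopropylsilyloxy)isochroman-4-yl 2,2,2-trichloroacetimidate F2. Activation with catalytic Me3SiOTf at −78 °C in the presence of phenol 16 should generate the benzylic cation, which the phenol captures anti to the C-3 methyl group. Stereocontrol then comes from the substrate instead of from inversion, and the fallback rejoins the route at 17.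

3. Step 6. Possible failures are anionic oxygen-to-carbon silyl migration in the ortho-silyloxy aryllithium, or slow acylation at the doubly ortho-substituted carbanion. The fallback sets out from 6 and avoids the carbanion by palladium-catalysed methoxycarbonylation (Pd(OAc)2, Xantphos, CO, MeOH, Et3N, toluene, 80 °C), coming back directly at 8; it makes no new compound (F0).

**Further compounds**

F1 | step 9 | 7-methoxy-3-methyl-6,8-bis(triisopropylsilyloxy)isochroman-1,4-dione (C-3 epimerising, no fixed configuration) | COc1c(O[Si](C(C)C)(C(C)C)C(C)C)cc2c(c1O[Si](C(C)C)(C(C)C)C(C)C)C(=O)OC(C)C2=O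
F2 | step 12 | (3R,4R)-7-methoxy-3-methyl-1-oxo-6,8-bis(triisopropylsilyloxy)isochroman-4-yl 2,2,2-trichloroacetimidate | COc1c(O[Si](C(C)C)(C(C)C)C(C)C)cc2c(c1O[Si](C(C)C)(C(C)C)C(C)C)C(=O)O[C@H](C)[C@@H]2OC(=N)C(Cl)(Cl)Cl
F0 | step 6 | none | none
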